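- Slowness comes first: in the winter run right-handed product has crept to 6% by 25.0 h while left-handed product stands at 39%, and a hand that slow could wear an excess down with waiting.

| flask | left-handed substrate | right-handed substrate | gas | remark | time |
|---|---|---|---|---|---|
| winter | 0.42 M | 0.42 M | 160 mM (held) | run made earlier |  |
| midnight | 0.66 M | 0.66 M | 160 mM (held) | run made earlier |  |
| teal | 0.30 M | 0.30 M | 160 mM (held) |  | 40 h |
| ochre | 0.30 M | 0.30 M | 160 mM (held) |  | 150 h |

| run | time / h | left-handed product / % | right-handed product / % |
|---|---|---|---|
| winter | 2.00 | 5 | 3 |
| winter | 4.00 | 15 | 0 |
| winter | 6.00 | 23 | 3 |
| winter | 12.0 | 36 | 2 |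
| winter | 25.0 | 39 | 6 |
| midnight | 5.00 | 14 | 0 |
| midnight | 10.0 | 24 | 1 |
| midnight | 15.0 | 33 | 5 |
| midnight | 20.0 | 36 | 4 |
| midnight | 25.0 | 36 | 5 |

(scatter of a reading: 1.5 percentage points)

- partner is single-handed; left-handed substrate and right-handed substrate are mirror images of each other, charged as a racemate, each of them at the stated concentration
- at the start none of the gas is in solution
- an excess is the difference of the two amounts in percent of their sum
- an excess is below zero if the other one leads
- the handed part of partner does not stay in what it makes, so the products of the two hands are mirror images too

- which of the two ends with the higher excess of left-handed product over right-handed product in the product ("neither" if they lie within 2 percentage points) (teal / ochre / neither)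
- excess of left-handed product over right-handed product in the product at the end, teal
- excess of left-handed product over right-handed product in the product at the end, ochre

- Pooling the last readings of both runs, taken at 25.0 h, gives 74.4% for the difference of the two products in percent of their sum, the late excess; this pooled reading carries a scatter of 4.3 percentage points.
- Turn the time first: by hand, a longer wait lowers the excess if right-handed product still grows. In the midnight run, from 20.0 h to 25.0 h, it goes from 4% to 5%, a step within the scatter of 1.5 points on a reading, and left-handed product stays at 36%.
- Turn the charge next: by hand, a change in charge could shift the share of the hands. The winter run reads 73.3% and the midnight run 75.6%, a gap smaller than the scatter, though teal's 0.30 M lies below both.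
- Our own reckoning therefore takes this as kinetic control and carries 74.4% over to teal and to ochre, though the runs show no reading after 25.0 h, so it expects neither to lead.
- The forecast differs: of the excess it says “It should decay with time” and gives 60% for teal, 22% for ochre, and teal as the higher.
- The flask gives 72.7% for teal and 72.1% for ochre, so the answer is neither. In ochre at 150 h, 0% of the left-handed charge and 0% of the right-handed charge are left, with half of the charge as decomposed reagent. The late excess stands 2.3 points above ochre, less than its scatter.

    left-handed substrate ⇌ achiral form (K = 1.21, k = 0.119 h⁻¹)
    right-handed substrate ⇌ achiral form (K = 1.21, k = 0.119 h⁻¹)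
    gas ⇌ partner, rate k3*(csat - [partner]) (kL = 0.473 h⁻¹)
    partner + left-handed substrate → left-handed product (k = 2.27 M⁻¹ h⁻¹)
    achiral form → decomposed reagent (k = 0.224 h⁻¹)
    partner + right-handed substrate → right-handed product (k = 0.120 M⁻¹ h⁻¹)

- For ochre read at 10 d, the late excess again gives 74.4%; the computed flask gives 72.1%.

(The earlier runs and the new flask were computed for substances that don't exist, and the scatter is random.)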